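(The numbers stand for no real mixture; the flask was simulated.)

The nucleophile is charged at 1.30 equiv to the electrophile, the buffer base at 1.00 equiv and the buffer acid at 0.100 equiv.

    electrophile + nucleophile → acid + target + leaving group (k1 = 0.0298 M⁻¹ s⁻¹)
    protonated nucleophile ⇌ nucleophile + acid, settled at all times (K2 = 2.5 × 10⁻⁷ M)
    buffer acid ⇌ buffer base + acid, settled at all times (K3 = 2.0 × 10⁻⁵ M)
    target ⇌ isomer of the product (K4 = 0.45, k4 = 2.97 × 10⁻⁴ s⁻¹)
    electrophile + target ⇌ idle adduct, settled at all times (K5 = 105 M⁻¹)

electrophile 16 mM; nucleophile 1.30 equiv; buffer base 1.00 equiv; buffer acid 0.100 equiv; time 10 min

- acid is the free proton; pH is minus the decimal logarithm of its molar concentration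
- percent here means electrophile units held: one idle adduct counts as two
- what is said of target includes idle adduct
- in an amount of target, one idle adduct counts as one target
- what has gone from electrophile into another species counts as reacted, even if it can come back
- run time (flask): 10 min

1. part of the electrophile that has reacted at 10 min
2. pH of the solution at 10 min

The first step is what I reckon from. Its rate constant times the nucleophile as charged times the time is 0.372: this is the clock, the lifetimes of a pseudo-first-order electrophile that the run allows. One minus the exponential of minus the clock gives a share of 31.1% reacted.

But the nucleophile does not stay as charged. Each turnover consumes one, and the acid released lands on a second rather than on the buffer base, because the buffer acid gives up its acid far more readily than the protonated nucleophile does. So the rate sags, and the pH falls as protonated nucleophile builds up.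

Against that, target once made binds further electrophile into idle adduct, which counts as reacted, and 1.7, the equilibrium constant of that step times the starting electrophile, is more than one. The two corrections push opposite ways, so I stay with 31.1%.

The forecast is higher than mine, at 33.4% and pH 6.98, and it says that the adduct equilibrium “depletes both electrophile and free target”.

The flask gives 33.5% and pH 6.98. The clock's share here stands 2.4 percentage points below the result, with 59% of the nucleophile left unbound. The neighbouring flask has 5.20 equiv of nucleophile, with the other charges and the time held. Its clock is 1.49, which gives a share of 77.4%. That flask gives 76.4% reacted, with 75% of its nucleophile left unbound.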